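Amounts first: count target plus starting material as a fraction of the starting material charged, and call this the live fraction s (the mass balance of those two).

| flask | starting material | reagent | second substrate | protic impurity | remark | time |
|---|---|---|---|---|---|---|
| beta | 0.20 M | 1.1 equiv | 1 equiv | 0.10 M | run made earlier |  |
| Friday's | 0.20 M | 1.10 equiv | 1.00 equiv | 0.200 M |  | 15 h |
| Tuesday's | 0.20 M | 1.10 equiv | 1.00 equiv | 0.200 M |  | 20 h |
| Saturday's | 0.20 M | 1.10 equiv | 1.00 equiv | 0.200 M |  | 25 h |

beta run (percent of the starting material charged)

| time / h | target / % | starting material / % |
|---|---|---|
| 0.833 | 27.9 | 52.2 |
| 1.50 | 31.8 | 41.3 |
| 2.50 | 34.7 | 32.0 |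
| 3.00 | 35.8 | 29.4 |
| 4.00 | 36.6 | 24.6 |
| 5.00 | 37.6 | 22.4 |

(each reading ± 0.3 percentage points)

- no earlier run changes the charge of protic impurity; that part of a forecast is a guess

* which of these there is most of at the end, counted by the starting material in it, Friday's (starting material / target)
* which of these there is most of at the end, counted by the starting material in it, Tuesday's (starting material / target)
* which of these there is most of at the end, counted by the starting material in it, Saturday's (starting material / target)
* how much there is at the end of the one of these that leads, in percent of the starting material charged: Friday's
* how much there is at the end of the one of these that leads, in percent of the starting material charged: Tuesday's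
* how much there is at the end of the one of these that leads, in percent of the starting material charged: Saturday's

1. In the beta run, s falls from 80.1% at 0.833 h to 60.0% at 5.00 h. I read this loss as starting material taken one to one by protic impurity, charged there at half the starting material.

2. So in the beta run the impurity left, as a fraction of the starting material charged, is s minus the 0.500 by which its charge falls short of the starting material's. The area under the starting-material readings is 1.34 h. The logarithm of the impurity's fall over that area gives 0.824 h⁻¹, the drain constant κ: the logarithmic fall of impurity per hour per unit fraction of starting material.

3. Friday's, Tuesday's and Saturday's flasks charge impurity equal to starting material, so impurity left equals s. Then 1/s starts at one and climbs at κ times w, the share of s that is starting material.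

4. Lower bound on target, as my own estimate and not a proof: hold w at the last beta reading, 0.373. Target is then 11.2% on Friday's, 8.76% on Tuesday's and 7.21% on Saturday's.

5. Upper bound: the plain one is the beta run's 37.6%. To tighten it, let target over starting material climb once more by the factor it climbed across the beta readings. That makes w 0.159, and target 28.3% on Friday's, 23.2% on Tuesday's and 19.6% on Saturday's.

6. Target leads at both bounds, since w stays under the share left to target. Friday's bracket is 0.403 powers of ten wide, so I commit to the logarithmic middles: 17.8% on Friday's, 14.3% on Tuesday's and 11.9% on Saturday's.

7. The forecast names target for each flask, with 25%, 25% and 25%: “I expect about 25%, flat from 15 to 25 h, assuming target is stable.” Friday's value lies below my upper bound, while Tuesday's and Saturday's lie above theirs.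

8. The flasks give target in the lead, at 19.2% on Friday's, 16.3% on Tuesday's and 14.1% on Saturday's, each below its upper bound and above its lower one.

    starting material + reagent ⇌ target (K = 75.0 M⁻¹, k = 0.00190 M⁻¹ s⁻¹)
    second substrate + reagent ⇌ second product (K = 66.0 M⁻¹, k = 0.00790 M⁻¹ s⁻¹)
    starting material + protic impurity → quenched substrate (k = 0.00120 M⁻¹ s⁻¹)

In Friday's flask, the step between starting material plus reagent and target has a relaxation half-life of 1.69 h at the asked time, that step alone and both ways together, short against the 15 h of the run, and target still falls from 25.8% at 7.50 h to 19.2% at 15.0 h. Between Friday's end and Saturday's end, 1/s climbs at 0.152 h⁻¹, against 0.144 h⁻¹ from 0.824 h⁻¹ and Friday's end share. The neighbour of Friday's flask, charged with 4.40 equiv of reagent, ends with 67.8% of target, and 0.824 h⁻¹ reads its mean w as 0.0360, against 0.267 for Friday's.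

The readings are simulated for substances that don't exist.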